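(All runs were computed on assumed constants; noise was put on by code.)

common to all: gas 15 mM (held)
- Wednesday's: substrate 0.27 M; run made earlier
- Friday's: substrate 0.60 M; run made earlier
- flask: substrate 0.40 M; time 30 h

| run | time / h | target / % | isomer of the product A / % | substrate / % |
|---|---|---|---|---|
| Wednesday's | 1.50 | 8.7 | 0.8 | 18.3 |
| Wednesday's | 5.00 | 24.8 | 1.2 | 0.3 |
| Wednesday's | 8.00 | 28.3 | 1.6 | 0.2 |
| Wednesday's | 12.0 | 28.3 | 2.5 | 0 |
| Wednesday's | 20.0 | 28.6 | 3.2 | 0.4 |
| Wednesday's | 25.0 | 27.6 | 4.4 | 0.3 |
| Friday's | 1.50 | 6.4 | 0 | 38.9 |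
| Friday's | 5.00 | 23.7 | 0.7 | 0.3 |
| Friday's | 8.00 | 27.0 | 1.9 | 0 |
| Friday's | 12.0 | 28.4 | 2.5 | 0.4 |
| Friday's | 20.0 | 29.1 | 3.6 | 0.2 |
| Friday's | 25.0 | 27.8 | 3.4 | 1.3 |

(standard deviation of a reading: 0.5 percentage points)

- at the start none of the gas is in solution

- share of target in target plus isomer of the product A at 50 min
- share of target in target plus isomer of the product A at 5.0 h
- share of target in target plus isomer of the product A at 30 h

- Late in these two runs, target in percent of charge holds still when the charge changes. At 20.0 h target reads 28.6% on Wednesday at 0.27 M and 29.1% on Friday at 0.60 M, although Friday's charge is larger. Early the runs part: at 1.50 h substrate reads 18.3% on Wednesday and 38.9% on Friday. So I pool both runs for the flask from 5.00 h on, where substrate reads 0.3% and 0.3%.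
- Gas stands at 15 mM in both runs and in the flask, so I carry it over as it is.
- The asked share of target in target plus isomer is the selectivity. Target's plateau, pooled from 12.0 h on, reads 28.3%. Pooled isomer at 25.0 h reads 3.90%. An error of 0.5 percentage points in the plateau moves the share at that time by 0.19 points.
- The same error in isomer moves that share by 1.4 points, which is more. So isomer's pace is the number to know.
- Pooled, isomer gains 3 points from 5.00 h to 25.0 h.
- My drift lifetime is 192 h: the hours in which isomer, at that pace, would equal target's plateau.
- At 30 h the flask has run 15.6% of one drift lifetime. I reckon isomer at 4.43% and a share of 86.5%.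
- The forecast gives 97% at 50 min, 96.3% at 5.0 h and 86.5% at 30 h, holding that “the isomer probably comes mainly from slow target isomerization”.
- The flask gives 98.2%, 96.5% and 84.6%, and the forecast stands within its margins.

    substrate + partner → intermediate + by-product (k = 2.14 M⁻¹ min⁻¹)
    intermediate ⇌ target (K = 0.504, k = 0.00339 min⁻¹)
    intermediate ⇌ isomer of the product A (K = 240, k = 4.90 × 10⁻⁵ min⁻¹)
    gas ⇌ partner, rate k4*(csat - [partner]) (kL = 0.425 min⁻¹)
    target ⇌ isomer of the product B (K = 0.430, k = 0.0132 min⁻¹)
    partner → decomposed reagent (k = 0.00246 min⁻¹)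

- At 30 h the flask holds target 27.9% and isomer 5.06%, more isomer than the 4.43% from the drift lifetime.
- The neighbouring flask starts from 0.10 M of substrate, with all else the same. Counted in percent of charge, it takes the same 192 h, so I reckon a share of 86.5% at 30 h.
- It holds target 27.9% and isomer 5.13%, a share of 84.5%.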